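## Retrosynthetic overview

1. Target 44 ⇐ 13,14-dihydro ketone 43 (late dehydrogenation) ⇐ 12-ol 42; γ-lactone ⇐ oxidative lactonisation of the C19 primary alcohol onto the C7 hydroxyl.
2. Ten-membered ring ⇐ C6–C7 Nozaki–Hiyama–Kishi closure of the (Z)-vinyl iodide/aldehyde 38.
3. C8/C17 ⇐ hydroxyl-directed epoxidation and Me3Al opening of allylic alcohol 33; C8–C9 bond ⇐ alkenylmagnesium 32 + C9 aldehyde 25.
4. C2–C6 arm ⇐ methyl ketone 15 + allylic bromide 19, then CBS reduction; ring A triad (C1, C10, C11) ⇐ ene-reductase desymmetrisation of dienone 6, vinyl cuprate addition, Rubottom oxidation.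
5. Ring order: ring A (the carbocycle of benzoic acid, present from the start) → ten-membered ring (step 28) → γ-lactone (step 30).

Assumptions: briarane numbering (C1–C20) is used for all intermediates, with β = the face of the C15 methyl on C1; the target is (1S,2R,5Z,7S,8S,9R,10S,11S,17R); the ene-reductase giving (S)-7 is picked from a panel of enantiocomplementary Old Yellow Enzyme homologues; the C12 carbinol configuration of 13–42 (drawn 12β) is inconsequential because C12 ends as the ketone.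

## Route

Step 1
Reactants: 1 benzoic acid
Product: 3 1-methylcyclohexa-2,5-diene-1-carboxylic acid, via Birch dienolate dianion 2 (not isolated)
Conditions: Li, NH3(l)/THF, −78 °C; then MeI; aq. HCl work-up
Reagents that add atoms: iodomethane CI
Why: Birch reduction of the benzoate gives the cross-conjugated dienolate, which is C-methylated at the carboxyl-bearing carbon (Birch reductive alkylation); no stereocentre is formed.

Step 2
Reactants: 3 1-methylcyclohexa-2,5-diene-1-carboxylic acid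
Product: 4 1-(1-methylcyclohexa-2,5-dien-1-yl)ethanone
Conditions: MeLi (2.2 equiv), Et2O, 0 → 23 °C; aq. NH4Cl
Reagents that add atoms: methyllithium [Li]C
Why: Addition of MeLi to the lithium carboxylate gives a stable gem-diolate that collapses to the methyl ketone only on work-up (carboxylic acid to methyl ketone).

Step 3
Reactants: 4 1-(1-methylcyclohexa-2,5-dien-1-yl)ethanone
Product: 5 2-methyl-2-(1-methylcyclohexa-2,5-dien-1-yl)-1,3-dioxolane
Conditions: (Me3SiOCH2)2, Me3SiOTf (cat.), CH2Cl2, −78 → −20 °C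
Reagents that add atoms: 1,2-bis(trimethylsilyloxy)ethane C[Si](C)(C)OCCO[Si](C)(C)C
Why: Noyori ketalisation works on the hindered ketone under aprotic conditions that leave the 1,4-diene alone, and gives the bulky C2 group needed later for facial control.

Step 4
Reactants: 5 2-methyl-2-(1-methylcyclohexa-2,5-dien-1-yl)-1,3-dioxolane
Product: 6 4-methyl-4-(2-methyl-1,3-dioxolan-2-yl)cyclohexa-2,5-dienone
Conditions: Rh2(C6H10NO)4 (dirhodium tetracaprolactamate, 1 mol%), t-BuOOH, K2CO3, CH2Cl2, 23 °C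
Reagents that add atoms: tert-butyl hydroperoxide CC(C)(C)OO
Why: Allylic oxidation of the doubly allylic CH2 gives the achiral, prochiral cross-conjugated dienone.

Step 5
Reactants: 6 4-methyl-4-(2-methyl-1,3-dioxolan-2-yl)cyclohexa-2,5-dienone
Product: 7 (S)-4-methyl-4-(2-methyl-1,3-dioxolan-2-yl)cyclohex-2-enone
Conditions: ene-reductase (flavin-dependent Old Yellow Enzyme class, YqjM type), NADP+ (cat.), NADP-accepting formate dehydrogenase, HCO2Na, potassium phosphate buffer pH 7.0, 5% DMSO, 30 °C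
Reagents that add atoms: none
Why: The ene-reductase transfers hydride from reduced flavin to one enantiotopic β-carbon and a proton to the α-carbon (biocatalytic asymmetric desymmetrisation), which sets the C1 quaternary centre as the first stereocentre, while the enone product is a much poorer substrate than the dienone.

Step 6
Reactants: 7 (S)-4-methyl-4-(2-methyl-1,3-dioxolan-2-yl)cyclohex-2-enone
Product: 8 (S)-2-iodo-4-methyl-4-(2-methyl-1,3-dioxolan-2-yl)cyclohex-2-enone
Conditions: I2, pyridine/CH2Cl2, 23 °C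
Reagents that add atoms: iodine II
Why: Johnson α-iodination of the enone (pyridine addition, iodination, elimination) leaves the quaternary centre untouched.

Step 7
Reactants: 8 (S)-2-iodo-4-methyl-4-(2-methyl-1,3-dioxolan-2-yl)cyclohex-2-enone
Product: 9 (S)-2,4-dimethyl-4-(2-methyl-1,3-dioxolan-2-yl)cyclohex-2-enone
Conditions: MeB(OH)2, PdCl2(dppf) (5 mol%), K3PO4, THF/H2O, 60 °C
Reagents that add atoms: methylboronic acid CB(O)O
Why: Suzuki–Miyaura cross-coupling of the α-iodoenone installs the C20 methyl on the future C11.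

Step 8
Reactants: 9 (S)-2,4-dimethyl-4-(2-methyl-1,3-dioxolan-2-yl)cyclohex-2-enone
Product: 10 trimethylsilyl enol ether of the 3-vinyl ketone (vinyl cis to the C1 methyl; trans to the dioxolanyl group)
Conditions: CH2=CHMgBr, CuBr·SMe2 (20 mol%), Me3SiCl, HMPA, THF, −78 °C; Et3N quench
Reagents that add atoms: vinylmagnesium bromide C=C[Mg]Br; chlorotrimethylsilane C[Si](C)(C)Cl
Why: In this copper-catalysed, silyl-chloride-accelerated conjugate addition the vinyl group enters anti to the bulky dioxolanyl group, which sets C10 (vinyl β, cis to C15), and the enolate is trapped regiospecifically as the tetrasubstituted silyl enol ether.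

Step 9
Reactants: 10 trimethylsilyl enol ether of the 3-vinyl ketone
Product: 12 α-hydroxy ketone (11α-OH; 11β-Me; 10β-vinyl; C2 as dioxolane), via α-silyloxy ketone 11 (not isolated)
Conditions: mCPBA (1.05 equiv), NaHCO3, CH2Cl2, −20 °C; then K2CO3 (cat.), MeOH, 0 °C
Reagents that add atoms: 3-chloroperbenzoic acid OOC(=O)c1cccc(Cl)c1
Why: Rubottom oxidation epoxidises the electron-rich enol ether (far faster than the vinyl group) on the α-face, anti to the C10 vinyl and the axial C15 methyl, so C11 is set with 11α-OH and 11β-methyl.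

Step 10
Reactants: 12 α-hydroxy ketone
Product: 13 trans-diol (11α-OH; 12β-OH)
Conditions: NaBH4, MeOH, 0 °C
Reagents that add atoms: none
Why: Axial hydride delivery from the α-face reduces the C12 ketone to the equatorial 12β-alcohol, masking the ketone; this centre is destroyed again in step 31.

Step 11
Reactants: 13 trans-diol
Product: 14 diol methyl ketone (C2 acetyl freed)
Conditions: 1 M aq. HCl, THF, 40 °C
Reagents that add atoms: water O
Why: Acid-catalysed ketal hydrolysis releases the C2 methyl ketone while the tertiary alcohol and the vinyl group are inert.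

Step 12
Reactants: 14 diol methyl ketone
Product: 15 12-O-tert-butyldimethylsilyl ether of 14
Conditions: t-BuMe2SiCl, imidazole, DMF, 40 °C
Reagents that add atoms: tert-butyldimethylsilyl chloride CC(C)(C)[Si](C)(C)Cl
Why: Silylation is selective for the secondary C12 hydroxyl because the tertiary C11 hydroxyl is too hindered.

Step 13
Reactants: 16 prop-2-yn-1-ol
Product: 18 (Z)-3-iodo-2-methylprop-2-en-1-ol, via cyclic alkenylmagnesium alkoxide 17 (not isolated)
Conditions: MeMgBr (2.5 equiv), CuI (10 mol%), THF, −10 → 23 °C; then I2, −30 °C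
Reagents that add atoms: methylmagnesium bromide C[Mg]Br; iodine II
Why: Alkoxide-directed anti-carbomagnesiation puts the methyl on the internal carbon and magnesium cis to CH2O, and iodinolysis with retention gives the (Z)-iodide (the C4–C6 unit with C16).

Step 14
Reactants: 18 (Z)-3-iodo-2-methylprop-2-en-1-ol
Product: 19 (Z)-3-bromo-1-iodo-2-methylprop-1-ene
Conditions: CBr4, PPh3, CH2Cl2, 0 °C
Reagents that add atoms: tetrabromomethane BrC(Br)(Br)Br
Why: The Appel reaction converts the primary allylic alcohol into the bromide without touching the alkene geometry.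

Step 15
Reactants: 15 12-O-silyl methyl ketone; 19 (Z)-3-bromo-1-iodo-2-methylprop-1-ene
Product: 21 ring A ketone bearing the (Z)-5-iodo-4-methylpent-4-enoyl group at C1, via dilithium enolate alkoxide 20 (not isolated)
Conditions: LiN(iPr)2 (2.2 equiv), THF, −78 °C; then 19, DMPU, −78 → −30 °C
Reagents that add atoms: none
Why: The methyl ketone can enolise only towards C3 (C1 is quaternary) and its kinetic lithium enolate is alkylated by the reactive allylic bromide (enolate alkylation), forming the C3–C4 bond.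

Step 16
Reactants: 21 ring A C2 ketone
Product: 22 (2R)-alcohol
Conditions: (S)-2-methyl-CBS-oxazaborolidine (0.5 equiv), catecholborane, toluene, −78 → −40 °C
Reagents that add atoms: none
Why: Corey–Bakshi–Shibata reduction under reagent control (quaternary C1 as the large group, C3H2 as the small one) sets C2 as R, and catecholborane does not hydroborate the alkenes.

Step 17
Reactants: 22 (2R)-alcohol
Product: 23 (2R)-butanoate
Conditions: (PrCO)2O, DMAP, Et3N, CH2Cl2, 23 → 40 °C
Reagents that add atoms: butanoic anhydride CCCC(=O)OC(=O)CCC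
Why: DMAP-catalysed acylation installs the final C2 butanoate on the secondary alcohol while the hindered tertiary C11 hydroxyl does not react.

Step 18
Reactants: 23 (2R)-butanoate
Product: 25 C9 aldehyde (formyl group on C10), via vicinal diol 24 (not isolated)
Conditions: K2OsO2(OH)4 (2 mol%), NaIO4, 2,6-lutidine, dioxane/H2O (3:1), 23 °C
Reagents that add atoms: sodium periodate [Na+].[O-]I(=O)(=O)=O
Why: Lemieux–Johnson cleavage takes the monosubstituted vinyl group and spares the electron-poor iodoalkene, and the lutidine buffer keeps C10 from epimerising.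

Step 19
Reactants: 26 but-2-yne-1,4-diol
Product: 27 4-[(4-methoxybenzyl)oxy]but-2-yn-1-ol
Conditions: NaH (1 equiv), 4-MeOC6H4CH2Cl, Bu4NI (cat.), THF/DMF, 0 → 23 °C (26 in threefold excess)
Reagents that add atoms: 4-methoxybenzyl chloride COc1ccc(CCl)cc1
Why: Williamson etherification with excess diol gives the mono-ether.

Step 20
Reactants: 27 4-[(4-methoxybenzyl)oxy]but-2-yn-1-ol
Product: 29 (Z)-3-iodo-4-[(4-methoxybenzyl)oxy]but-2-en-1-ol, via cyclic alkenyl alanate 28 (not isolated)
Conditions: NaAlH2(OCH2CH2OMe)2, THF, 0 °C; then I2, −78 °C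
Reagents that add atoms: iodine II
Why: Alkoxide-directed trans-hydroalumination places aluminium on the carbon distal to the free hydroxyl and cis to it, and iodinolysis with retention gives the (Z)-3-iodide.

Step 21
Reactants: 29 (Z)-3-iodo-4-[(4-methoxybenzyl)oxy]but-2-en-1-ol
Product: 30 (Z)-tert-butyl({3-iodo-4-[(4-methoxybenzyl)oxy]but-2-en-1-yl}oxy)diphenylsilane
Conditions: t-BuPh2SiCl, imidazole, CH2Cl2, 23 °C
Reagents that add atoms: tert-butyl(chloro)diphenylsilane CC(C)(C)[Si](Cl)(c1ccccc1)c1ccccc1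
Why: Silylation protects the future C19 hydroxyl orthogonally to the 4-methoxybenzyl ether on C7.

Step 22
Reactants: 25 C9 aldehyde; 30 (Z)-alkenyl iodide
Product: 33 (9R)-allylic alcohol (C8=C17 alkene with C19H2 cis to C9), via alkenyllithium 31 (not isolated), via alkenylmagnesium bromide 32 (not isolated)
Conditions: 30 (3 equiv), t-BuLi (6 equiv), Et2O, −78 °C; MgBr2·OEt2; then 25, THF, −78 °C; aq. NH4Cl
Reagents that add atoms: none
Why: Iodine–lithium exchange with retention, transmetalation and 1,2-addition form the C8–C9 bond; the C11 magnesium alkoxide chelates the aldehyde and attack anti to the quaternary C1 (the Felkin–Anh sense as well) gives 9R, while ester and vinyl iodide survive at −78 °C.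

Step 23
Reactants: 33 (9R)-allylic alcohol
Product: 34 epoxy alcohol (8,17-epoxide syn to the C9 hydroxyl)
Conditions: mCPBA (1.1 equiv), NaHCO3, CH2Cl2, 0 °C
Reagents that add atoms: 3-chloroperbenzoic acid OOC(=O)c1cccc(Cl)c1
Why: In this Henbest hydroxyl-directed epoxidation, A(1,3) strain between C9–H and the cis C19H2 group fixes the conformer and the peracid is delivered from the C9–OH face (threo), which sets C8; the iodoalkene is too electron-poor to compete.

Step 24
Reactants: 34 epoxy alcohol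
Product: 35 8,9-diol with the C18 methyl on C17
Conditions: Me3Al (4 equiv), hexane/CH2Cl2, −30 → 0 °C; aq. NH4Cl
Reagents that add atoms: trimethylaluminium C[Al](C)C
Why: Aluminium-alkoxide-assisted SN2 opening of the 2,3-epoxy alcohol occurs at the distal, less substituted C17 with inversion (C8 is quaternary and doubly β-oxygenated), setting C17 and keeping the C8–O bond.

Step 25
Reactants: 35 8,9-diol
Product: 36 9-acetate
Conditions: Ac2O, DMAP, Et3N, CH2Cl2, 23 → 40 °C
Reagents that add atoms: acetic anhydride CC(=O)OC(C)=O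
Why: Acylation takes the only secondary hydroxyl (C9), leaving the tertiary C8 and C11 hydroxyls free.

Step 26
Reactants: 36 9-acetate
Product: 37 C7 primary alcohol
Conditions: DDQ, CH2Cl2/pH 7 buffer (10:1), 0 °C
Reagents that add atoms: none
Why: Oxidative cleavage of the 4-methoxybenzyl ether is orthogonal to the silyl ethers, esters and the vinyl iodide.

Step 27
Reactants: 37 C7 primary alcohol
Product: 38 C7 aldehyde (α-hydroxy aldehyde)
Conditions: SO3·pyridine, DMSO, iPr2NEt, CH2Cl2, 0 °C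
Reagents that add atoms: none
Why: Parikh–Doering oxidation converts the neopentyl primary alcohol to the aldehyde without glycol cleavage of the adjacent tertiary carbinol.

Step 28
Reactants: 38 C7 aldehyde
Product: 39 (7S)-macrocyclic allylic alcohol (ten-membered ring closed)
Conditions: CrCl2 (20 equiv), NiCl2 (0.2 equiv), DMSO, 23 °C, 2 mM, slow addition of 38
Reagents that add atoms: none
Why: In the Nozaki–Hiyama–Kishi reaction the (Z)-alkenyl iodide is converted with retention into an alkenylchromium species that adds only to the aldehyde and closes the ring, and chromium bridging the aldehyde oxygen and the free C8 hydroxyl with attack from the C9-tethered face gives 7S.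

Step 29
Reactants: 39 (7S)-macrocyclic allylic alcohol
Product: 40 pentaol (C19, C12, C7, C8 and C11 hydroxyls free)
Conditions: HF·pyridine, pyridine, THF, 0 → 23 °C
Reagents that add atoms: none
Why: Buffered fluoride removes both silyl ethers and leaves the two esters and the allylic alcohol intact.

Step 30
Reactants: 40 pentaol
Product: 42 γ-lactone (C19 carbonyl; O on C7), via lactol 41 (not isolated)
Conditions: [Cu(MeCN)4]OTf (10 mol%), 2,2'-bipyridine, TEMPO, N-methylimidazole, air, MeCN, 23 °C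
Reagents that add atoms: none
Why: Copper/nitroxyl aerobic oxidation is selective for the primary C19 alcohol; the aldehyde is captured by the C7 hydroxyl (C9 is acetylated) and the lactol is oxidised on to the trans-fused lactone (oxidative lactonisation) without cleaving the vicinal diols.

Step 31
Reactants: 42 γ-lactone 12-ol
Product: 43 C12 ketone (13,14-dihydro target)
Conditions: Pr4N[RuO4] (5 mol%), N-methylmorpholine N-oxide, 4 Å molecular sieves, CH2Cl2, 23 °C
Reagents that add atoms: none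
Why: Ley–Griffith oxidation converts the only secondary alcohol into the ketone, and the tertiary C8 and C11 hydroxyls cannot be oxidised.

Step 32
Reactants: 43 C12 ketone
Product: 44 CNP0346936.2 (target)
Conditions: IBX·4-methoxypyridine N-oxide (3 equiv), DMSO, 23 → 40 °C
Reagents that add atoms: none
Why: IBX dehydrogenation of the ketone can only go towards C13 because C11 is quaternary, giving the C13=C14 enone and leaving all stereocentres untouched.

## Compound list

1 | benzoic acid | OC(=O)c1ccccc1 | starting material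
2 | dilithium (cyclohexa-2,5-dien-1-ylidene)methanediolate (Birch dienolate dianion) | [Li+].[Li+].[O-]C([O-])=C1C=CCC=C1 | intermediate
3 | 1-methylcyclohexa-2,5-diene-1-carboxylic acid | CC1(C=CCC=C1)C(O)=O | intermediate
4 | 1-(1-methylcyclohexa-2,5-dien-1-yl)ethanone | CC(=O)C1(C)C=CCC=C1 | intermediate
5 | 2-methyl-2-(1-methylcyclohexa-2,5-dien-1-yl)-1,3-dioxolane | CC1(OCCO1)C1(C)C=CCC=C1 | intermediate
6 | 4-methyl-4-(2-methyl-1,3-dioxolan-2-yl)cyclohexa-2,5-dienone | CC1(OCCO1)C1(C)C=CC(=O)C=C1 | intermediate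
7 | (S)-4-methyl-4-(2-methyl-1,3-dioxolan-2-yl)cyclohex-2-enone | O=C1C=C[C@](C2(C)OCCO2)(C)CC1 | intermediate
8 | (S)-2-iodo-4-methyl-4-(2-methyl-1,3-dioxolan-2-yl)cyclohex-2-enone | O=C1C(I)=C[C@](C2(C)OCCO2)(C)CC1 | intermediate
9 | (S)-2,4-dimethyl-4-(2-methyl-1,3-dioxolan-2-yl)cyclohex-2-enone | O=C1C(C)=C[C@](C2(C)OCCO2)(C)CC1 | intermediate
10 | 1-(trimethylsilyloxy)-2,4-dimethyl-4-(2-methyl-1,3-dioxolan-2-yl)-3-vinylcyclohex-1-ene (vinyl cis to the 4-methyl) | C[Si](C)(C)OC1=C(C)[C@H](C=C)[C@](C2(C)OCCO2)(C)CC1 | intermediate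
11 | 2,4-dimethyl-4-(2-methyl-1,3-dioxolan-2-yl)-2-(trimethylsilyloxy)-3-vinylcyclohexanone (11α-OSiMe3; 11β-Me; 10β-vinyl) | C=C[C@@H]1[C@](C)(CCC(=O)[C@@]1(C)O[Si](C)(C)C)C1(C)OCCO1 | intermediate
12 | 2-hydroxy-2,4-dimethyl-4-(2-methyl-1,3-dioxolan-2-yl)-3-vinylcyclohexanone (11α-OH; 11β-Me; 10β-vinyl; 1β-Me) | C=C[C@@H]1[C@](C)(CCC(=O)[C@@]1(C)O)C1(C)OCCO1 | intermediate
13 | trans-diol of 12 (11α-OH; 12β-OH) | C=C[C@@H]1[C@](C)(CC[C@H](O)[C@@]1(C)O)C1(C)OCCO1 | intermediate
14 | diol methyl ketone (1-acetyl; 11α-OH; 12β-OH; 10β-vinyl) | C=C[C@@H]1[C@](C)(CC[C@H](O)[C@@]1(C)O)C(C)=O | intermediate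
15 | 12-O-tert-butyldimethylsilyl ether of 14 | C=C[C@@H]1[C@](C)(CC[C@H](O[Si](C)(C)C(C)(C)C)[C@@]1(C)O)C(C)=O | intermediate
16 | prop-2-yn-1-ol | C#CCO | starting material
17 | cyclic (Z)-alkenylmagnesium alkoxide (4-methyl-2,5-dihydro-1,2-oxamagnesole) | CC1=C[Mg]OC1 | intermediate
18 | (Z)-3-iodo-2-methylprop-2-en-1-ol | OC/C(C)=C\I | intermediate
19 | (Z)-3-bromo-1-iodo-2-methylprop-1-ene | BrC/C(C)=C\I | intermediate
20 | dilithium enolate alkoxide of 15 | C=C[C@@H]1[C@](C)(CC[C@H](O[Si](C)(C)C(C)(C)C)[C@@]1(C)O[Li])C(=C)O[Li] | intermediate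
21 | ring A C2 ketone with the (Z)-5-iodo-4-methylpent-4-enoyl group on C1 | C=C[C@@H]1[C@](C)(CC[C@H](O[Si](C)(C)C(C)(C)C)[C@@]1(C)O)C(=O)CC/C(C)=C\I | intermediate
22 | (2R)-alcohol from 21 | C=C[C@@H]1[C@](C)(CC[C@H](O[Si](C)(C)C(C)(C)C)[C@@]1(C)O)[C@H](O)CC/C(C)=C\I | intermediate
23 | (2R)-butanoate of 22 | C=C[C@@H]1[C@](C)(CC[C@H](O[Si](C)(C)C(C)(C)C)[C@@]1(C)O)[C@H](OC(=O)CCC)CC/C(C)=C\I | intermediate
24 | vicinal diol from the C10 vinyl group of 23 (mixture at the new carbinol) | OCC(O)[C@@H]1[C@](C)(CC[C@H](O[Si](C)(C)C(C)(C)C)[C@@]1(C)O)[C@H](OC(=O)CCC)CC/C(C)=C\I | intermediate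
25 | C9 aldehyde (10β-formyl) | O=C[C@@H]1[C@](C)(CC[C@H](O[Si](C)(C)C(C)(C)C)[C@@]1(C)O)[C@H](OC(=O)CCC)CC/C(C)=C\I | intermediate
26 | but-2-yne-1,4-diol | OCC#CCO | starting material
27 | 4-[(4-methoxybenzyl)oxy]but-2-yn-1-ol | COc1ccc(COCC#CCO)cc1 | intermediate
28 | sodium cyclic alkenyl alanate from 27 | [Na+].COCCO[Al-]1(OCCOC)OCC=C1COCc1ccc(OC)cc1 | intermediate
29 | (Z)-3-iodo-4-[(4-methoxybenzyl)oxy]but-2-en-1-ol | COc1ccc(COC/C(I)=C/CO)cc1 | intermediate
30 | (Z)-tert-butyl({3-iodo-4-[(4-methoxybenzyl)oxy]but-2-en-1-yl}oxy)diphenylsilane | COc1ccc(COC/C(I)=C/CO[Si](c2ccccc2)(c2ccccc2)C(C)(C)C)cc1 | intermediate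
31 | alkenyllithium from 30 (geometry retained) | COc1ccc(COC/C([Li])=C/CO[Si](c2ccccc2)(c2ccccc2)C(C)(C)C)cc1 | intermediate
32 | alkenylmagnesium bromide from 31 | COc1ccc(COC/C([Mg]Br)=C/CO[Si](c2ccccc2)(c2ccccc2)C(C)(C)C)cc1 | intermediate
33 | (9R)-allylic alcohol (C8=C17; C7H2 4-methoxybenzyl ether; C19H2 silyl ether cis to C9) | COc1ccc(COC/C(=C/CO[Si](c2ccccc2)(c2ccccc2)C(C)(C)C)[C@H](O)[C@@H]2[C@](C)(CC[C@H](O[Si](C)(C)C(C)(C)C)[C@@]2(C)O)[C@H](OC(=O)CCC)CC/C(C)=C\I)cc1 | intermediate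
34 | 8,17-epoxy-9-ol (epoxide oxygen syn to 9-OH; C8 as in the target) | COc1ccc(COC[C@]2(O[C@@H]2CO[Si](c3ccccc3)(c3ccccc3)C(C)(C)C)[C@H](O)[C@@H]2[C@](C)(CC[C@H](O[Si](C)(C)C(C)(C)C)[C@@]2(C)O)[C@H](OC(=O)CCC)CC/C(C)=C\I)cc1 | intermediate
35 | 8,9-diol with 17-methyl (C8, C9, C17 as in the target) | COc1ccc(COC[C@@](O)([C@@H](C)CO[Si](c2ccccc2)(c2ccccc2)C(C)(C)C)[C@H](O)[C@@H]2[C@](C)(CC[C@H](O[Si](C)(C)C(C)(C)C)[C@@]2(C)O)[C@H](OC(=O)CCC)CC/C(C)=C\I)cc1 | intermediate
36 | 9-acetate of 35 | COc1ccc(COC[C@@](O)([C@@H](C)CO[Si](c2ccccc2)(c2ccccc2)C(C)(C)C)[C@H](OC(C)=O)[C@@H]2[C@](C)(CC[C@H](O[Si](C)(C)C(C)(C)C)[C@@]2(C)O)[C@H](OC(=O)CCC)CC/C(C)=C\I)cc1 | intermediate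
37 | C7 primary alcohol (7,8-diol; 9-acetate) | OC[C@@](O)([C@@H](C)CO[Si](c1ccccc1)(c1ccccc1)C(C)(C)C)[C@H](OC(C)=O)[C@@H]1[C@](C)(CC[C@H](O[Si](C)(C)C(C)(C)C)[C@@]1(C)O)[C@H](OC(=O)CCC)CC/C(C)=C\I | intermediate
38 | C7 aldehyde (seco iodo-aldehyde) | O=C[C@@](O)([C@@H](C)CO[Si](c1ccccc1)(c1ccccc1)C(C)(C)C)[C@H](OC(C)=O)[C@@H]1[C@](C)(CC[C@H](O[Si](C)(C)C(C)(C)C)[C@@]1(C)O)[C@H](OC(=O)CCC)CC/C(C)=C\I | intermediate
39 | (7S)-macrocyclic allylic alcohol (5Z; 19-O- and 12-O-silyl ethers) | CCCC(=O)O[C@@H]1CC/C(C)=C\[C@H](O)[C@@](O)([C@@H](C)CO[Si](c2ccccc2)(c2ccccc2)C(C)(C)C)[C@H](OC(C)=O)[C@@H]2[C@]1(C)CC[C@H](O[Si](C)(C)C(C)(C)C)[C@@]2(C)O | intermediate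
40 | desilylated pentaol | CCCC(=O)O[C@@H]1CC/C(C)=C\[C@H](O)[C@@](O)([C@@H](C)CO)[C@H](OC(C)=O)[C@@H]2[C@]1(C)CC[C@H](O)[C@@]2(C)O | intermediate
41 | lactol (C19 hemiacetal with O7; mixture at C19) | CCCC(=O)O[C@@H]1CC/C(C)=C\[C@@H]2OC(O)[C@H](C)[C@@]2(O)[C@H](OC(C)=O)[C@@H]2[C@]1(C)CC[C@H](O)[C@@]2(C)O | intermediate
42 | γ-lactone 12β-ol | CCCC(=O)O[C@@H]1CC/C(C)=C\[C@@H]2OC(=O)[C@H](C)[C@@]2(O)[C@H](OC(C)=O)[C@@H]2[C@]1(C)CC[C@H](O)[C@@]2(C)O | intermediate
43 | 13,14-dihydro target (C12 ketone) | CCCC(=O)O[C@@H]1CC/C(C)=C\[C@@H]2OC(=O)[C@H](C)[C@@]2(O)[C@H](OC(C)=O)[C@@H]2[C@]1(C)CCC(=O)[C@@]2(C)O | intermediate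
44 | CNP0346936.2 | CCCC(=O)O[C@@H]1CC/C(C)=C\[C@@H]2OC(=O)[C@H](C)[C@@]2(O)[C@H](OC(C)=O)[C@@H]2[C@]1(C)C=CC(=O)[C@@]2(C)O | target

## Step count and risk

Total step count: 32. Longest linear sequence: 27 steps (benzoic acid to 44: steps 1–12, 15–18, 22–32).

The three steps most likely to fail:

Step 28 (ring closure and C7 configuration). The ten-membered ring may close with the wrong sense at C7 or as a mixture. The fallback sets out from aldehyde 38: if the closure gives the C7-epimeric macrocyclic alcohol F1, alone or mixed with 39, the allylic alcohol is oxidised with MnO2 in CH2Cl2 to the macrocyclic C7 enone F2. F2 is then reduced with Zn(BH4)2 in Et2O at −30 °C; zinc chelated between the C7 carbonyl and the free C8 hydroxyl, with hydride entering from the ring periphery, gives the 7S alcohol, and the route is rejoined at 39.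

Step 22 (C8–C9 bond and C9 configuration). Addition to the hindered aldehyde may be poorly selective.

Step 32 (late dehydrogenation). IBX may be sluggish or unselective on the polyfunctional ketone. The fallback sets out from ketone 43: Me3SiOTf and Et3N in CH2Cl2 (−78 → 0 °C) give the C12 trimethylsilyl enol ether 8,11-bis(trimethylsilyl) ether F3. Pd(OAc)2 in MeCN (Saegusa–Ito oxidation) turns F3 into the bis-silylated enone F4, and HF·pyridine removes the two silyl ethers to reach 44.

## Further compounds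

F1 | step 28 | C7-epimeric macrocyclic alcohol (7R) | CCCC(=O)O[C@@H]1CC/C(C)=C\[C@@H](O)[C@@](O)([C@@H](C)CO[Si](c2ccccc2)(c2ccccc2)C(C)(C)C)[C@H](OC(C)=O)[C@@H]2[C@]1(C)CC[C@H](O[Si](C)(C)C(C)(C)C)[C@@]2(C)O
F2 | step 28 | macrocyclic C7 enone | CCCC(=O)O[C@@H]1CC/C(C)=C\C(=O)[C@@](O)([C@@H](C)CO[Si](c2ccccc2)(c2ccccc2)C(C)(C)C)[C@H](OC(C)=O)[C@@H]2[C@]1(C)CC[C@H](O[Si](C)(C)C(C)(C)C)[C@@]2(C)O
F3 | step 32 | C12 trimethylsilyl enol ether 8,11-bis(trimethylsilyl) ether | CCCC(=O)O[C@@H]1CC/C(C)=C\[C@@H]2OC(=O)[C@H](C)[C@@]2(O[Si](C)(C)C)[C@H](OC(C)=O)[C@@H]2[C@]1(C)CC=C(O[Si](C)(C)C)[C@@]2(C)O[Si](C)(C)C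
F4 | step 32 | bis-silylated enone (8,11-bis-O-trimethylsilyl target) | CCCC(=O)O[C@@H]1CC/C(C)=C\[C@@H]2OC(=O)[C@H](C)[C@@]2(O[Si](C)(C)C)[C@H](OC(C)=O)[C@@H]2[C@]1(C)C=CC(=O)[C@@]2(C)O[Si](C)(C)C
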